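The earlier runs and the new flask are calculated for an exercise; scatter was added.

In this closed, stirred vessel I treat the target as a tank level: substrate feeds it, and a drain takes it on to over-reaction product or back to substrate, both flows first-order. Neither target step on the list of suspects has free catalyst in it, so I expect the two runs to share the ratio at which feed equals drain.

| setting | Wednesday's | Saturday's | flask |
|---|---|---|---|
| substrate | 0.068 M | 0.068 M | 0.068 M |
| free catalyst | 1 mM | 0.67 mM | 1.0 mM |
| remark | the very flask that is asked about, followed so far | run made earlier |  |
| time |  |  | 1.0 h |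

| run | time / min | target / % | substrate / % |
|---|---|---|---|
| Wednesday's | 5.00 | 14.3 | 77.6 |
| Wednesday's | 8.00 | 19.0 | 67.2 |
| Wednesday's | 12.0 | 23.0 | 55.2 |
| Wednesday's | 20.0 | 24.3 | 40.3 |
| Wednesday's | 30.0 | 21.7 | 28.0 |
| Saturday's | 5.00 | 14.8 | 78.7 |
| Saturday's | 8.00 | 19.5 | 68.3 |
| Saturday's | 15.0 | 24.8 | 51.7 |
| Saturday's | 25.0 | 24.5 | 35.9 |
| Saturday's | 40.0 | 19.8 | 22.4 |

(each reading ± 0.5 percentage points)

* the moment within 1.0 h at which there is most target
* the amount of target, in percent of the substrate charged, at that time
* the first time at which target reaches 7.3%, in the same percent, in min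

- the numbers in the tables scatter by 0.5 percentage points (one standard deviation)
- on the list of suspects stand: substrate <-> target; substrate + free catalyst <-> isomer of the product + free catalyst; target -> over-reaction product; substrate + free catalyst -> spent catalyst

The first way uses Wednesday's run. Target climbs 0.0157 min⁻¹ between 5.00 min and 8.00 min, and it changes by −0.00260 min⁻¹ between 20.0 min and 30.0 min. Writing feed minus drain for both windows, at their mean levels, gives two equations in two constants. Solving them gives 0.558 for target over substrate when feed equals drain, the peak ratio.

The second way uses Saturday's run, with 0.67 mM of free catalyst. Target stands nearly level at 24.8% and 24.5% at 15.0 min and 25.0 min, so the top lies about midway, and the mean readings there give 0.563. These two ways use different readings from different runs, and they agree, so I trust the ratio.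

In Wednesday's run the ratio climbs from 0.417 at 12.0 min to 0.603 at 20.0 min. Interpolating, it reaches the peak ratio at 18.1 min, with substrate near 43.9%, so I reckon the target's top at 24.5%.

The forecast says 0.3 h (0.26 h to 0.35 h), 24.6% (24% to 25.2%) and 2.2 min (1.9 min to 2.6 min), holding that “the target must form mainly without catalyst”.

The flask gives 0.305 h, 24.4% and 2.17 min.

    substrate ⇌ target (K = 2.70, k = 6.40 × 10⁻⁴ s⁻¹)
    substrate + free catalyst ⇌ isomer of the product + free catalyst, rate k2*[substrate]*[free catalyst] forward; the back reaction follows from the equilibrium constant (K = 2.70, k = 0.270 L mol⁻¹ s⁻¹)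
    target → over-reaction product (k = 8.90 × 10⁻⁴ s⁻¹)
    substrate + free catalyst → spent catalyst (k = 0.00980 L mol⁻¹ s⁻¹)

At 0.305 h the flask holds substrate 42.9% and target 24.4%, a ratio of 0.569, beside the peak ratio of 0.558 that I read from Wednesday's run. Taking each step net, the flask makes target 1.39 times as fast as it uses it up at 0.217 h, but 0.502 times as fast at 1.00 h. The flask left until 15 min ends at a ratio of 0.489, below the peak ratio I read, and the highest target it reaches is 24.0%, with 24.0% at its end.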